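(The constants are assumed; the rest is arithmetic.)

In a one-step world the electrophile has a single partner, the nucleophile, and at a fixed time the more of it you charge, the further the electrophile goes. Two chemists argue whether this flask is such a world.

| setting | Saturday's | Tuesday's | Sunday's |
|---|---|---|---|
| electrophile | 0.28 M | 0.28 M | 0.28 M |
| nucleophile | 0.270 M | 0.400 M | 0.600 M |
| time | 3.0 h | 3.0 h | 3.0 h |

    electrophile + nucleophile → acid set free + target (k1 = 0.0912 L mol⁻¹ min⁻¹)
    nucleophile + acid set free ⇌ protonated nucleophile, settled at all times (K2 = 285 L mol⁻¹)
    2 electrophile → self-condensation product (k3 = 0.169 L mol⁻¹ min⁻¹)
    electrophile + target → side product (k4 = 0.0108 L mol⁻¹ min⁻¹)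
    electrophile ⇌ dormant form (K5 = 3.28, k5 = 0.0299 min⁻¹)

- part of the electrophile that has reacted at the end, Saturday's
- part of the electrophile that has reacted at the end, Tuesday's
- part of the electrophile that has reacted at the end, Sunday's
- what raising the concentration of nucleophile from its lowest to its highest value here does to the part of the electrophile that has reacted (changes below 5 percentage points count as none) (it falls / no change / it rises)

- in percentages every species weighs as the electrophile in it: one self-condensation product or side product counts as two
- a step written with two of one species runs at k times the square of its concentration and takes two of it each time
- what has gone from electrophile into another species counts as reacted, even if it can come back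
- run time (Saturday's): 3.0 h

The first chemist holds to the one-step view. Acid set free is caught at once, she says, since K2 times [nucleophile] is 77 on Saturday's, so each turn costs two nucleophile. By her view Saturday's stops near 48.2%, while Sunday's nucleophile covers 107% of the electrophile, so the part reacted rises.

The second chemist counts doors: what has gone from electrophile into another species counts as reacted. A free electrophile on Saturday's starts with 0.0246 min⁻¹ through the nucleophile, 0.0946 min⁻¹ through self-condensation and 0.0299 min⁻¹ into the dormant form. That makes 0.149 min⁻¹. On Sunday's the nucleophile is 2.22 times Saturday's, yet the sum is 0.179 min⁻¹. The forecast is her number: 95.3%, 97.4% and 98.6%, with the verdict no change, on the ground that “dormant form counts as reacted”.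

My own reckoning follows one molecule. At the first fork it enters the dormant form with chance k5 over the door sum, 0.201 on Saturday's. From there it comes back at 0.009116 min⁻¹. Taking free electrophile as low by then, I drop self-condensation at this second fork. The return ratio, free electrophile standing per dormant form, is the back rate over k5 + k1[nucleophile]. With the charges it is 0.167 on Saturday's, 0.137 on Tuesday's and 0.108 on Sunday's. The chance at the start times this ratio is my estimate of the electrophile left. So I expect 96.6% reacted on Saturday's, 97.4% on Tuesday's and 98.2% on Sunday's. On Saturday's mine is above the forecast by 1.3 percentage points, and on Sunday's it is below by 0.4 points.

The flask gives 96.1%, 97.2% and 98.3%, a rise of 2.2 points, less than 5 points, so the verdict is no change. The rise the first chemist expected stands in the target, 28.0% on Saturday's and 48.9% on Sunday's at 3.00 h. Tuesday's flask read at 5.00 h has 40.1% of its nucleophile free. Putting that in place of the charge turns Tuesday's return ratio into 0.205. Times the dormant form, 9.98%, this gives 2.04%, and the electrophile there stands at 2.02%.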